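The runs were generated by integration on assumed constants; scatter was added.

Compare the blue flask with the green run: the gas is held at 14 mM in both, but blue has twice the substrate, and it keeps more of it in percent of its charge, 55.0% after 30.0 h against 42.8% in green after 15.0 d.

| flask | substrate | gas | remark | time |
|---|---|---|---|---|
| blue | 0.10 M | 14 mM (held) | the very flask that is asked about, followed so far |  |
| green | 0.050 M | 14 mM (held) | run made earlier |  |
| flask | 0.10 M | 14 mM (held) |  | 15 d |

blue run (percent of the substrate charged)

| time / h | substrate / % | target / % | isomer of the product / % |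
|---|---|---|---|
| 2.00 | 61.3 | 36.5 | 0.8 |
| 6.00 | 58.7 | 35.2 | 6.3 |
| 10.0 | 58.0 | 33.1 | 9.0 |
| 15.0 | 57.1 | 31.4 | 11.4 |
| 20.0 | 56.3 | 29.6 | 14.3 |
| 30.0 | 55.0 | 29.4 | 17.0 |

green run (percent of the substrate charged)

| time / d | substrate / % | target / % | isomer of the product / % |
|---|---|---|---|
| 1.25 | 43.5 | 36.3 | 19.7 |
| 2.08 | 41.8 | 34.7 | 23.5 |
| 3.00 | 41.9 | 33.9 | 24.0 |
| 5.00 | 42.2 | 33.9 | 23.5 |
| 10.0 | 42.2 | 34.6 | 23.9 |
| 15.0 | 42.8 | 34.3 | 23.2 |

(readings scatter by 0.5 percentage points)

1. conversion of substrate at 15 d
2. amount of target at 15 d, in percent of the substrate charged
3. amount of isomer of the product at 15 d, in percent of the substrate charged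
4. amount of target if the flask were left three thousand times as long, in percent of the substrate charged

Find what holds still and freeze it. The gas is held, so fold it into a constant. Suppose that each substrate consumed gives target plus one by-product that stays in solution. Let c be the charge and S, P and E the fractions of it found as substrate, target and isomer. Green's last row then gives 0.0230 M for the stall quotient Q = c(P+E)P/S, the by-product concentration times target over substrate. Blue's first reading, after 2.00 h, gives 0.0222 M, a check from another charge and another time. Since c stands on top, and P+E with it, take this as thermodynamic control: at one Q, blue with its larger charge stops at lower conversion.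

Freeze the second ratio too. Green reads ρ = E/P = 0.676 and shows no drift from 3.00 d onward, and the asked 15 d is later than that. With x the conversion, write Q = c·x·x / [(1+ρ)(1−x)]. Put L = Q(1+ρ)/c, which is 0.386 for blue, and solve the quadratic. My reckoning gives 45.8% conversion, with 27.3% target and 18.5% isomer.

The forecast says 46.1% conversion, 27.4% target, 18.8% isomer and 27.4% target after the long wait, since “the long-time value should be the same”. My conversion lies 0.30 percentage points below it.

The simulation gives 46.3% conversion. In percent of the substrate charged, the target stands at 27.6%, and after the long wait at 27.6%. The isomer of the product stands at 18.8%.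

    substrate + reagent ⇌ target + by-product (K = 1.70, k = 83.0 M⁻¹ h⁻¹)
    gas ⇌ reagent, rate k2*(csat - [reagent]) (kL = 6.80 h⁻¹)
    target ⇌ isomer of the product (K = 0.680, k = 0.0340 h⁻¹)

In the flask, the largest change of the share of substrate, target or isomer of the product over the second half of the time is 0 points. Carry Q to a neighbour charged with 0.025 M: there L is 1.54, the same quadratic gives 69.1%, and that flask reaches 69.7% conversion.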